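## Retrosynthetic overview

1. Target ⇐ 13‑O‑acetylation and desilylation ⇐ ten‑membered ring made last by a four‑atom radical ring expansion (1,5‑acyl shift of C1 from C6 to C2) of a keto‑butenolide carrying a 4‑iodobutyl arm on its ring‑fusion carbon; the same step creates the C5=C6 enol‑lactone alkene.
2. Iodobutyl arm (C2–C5 with the C4 carbinol) ⇐ C‑acetonylation at C6, catalyst‑controlled vinyl addition to the methyl ketone, hydroboration–iodination.
3. Ring B keto‑butenolide ⇐ intramolecular Claisen acylation of the butenolide γ‑carbon by a trans‑α‑methyl‑γ‑lactone (C8 and C10 already set).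
4. Lactone ⇐ asymmetric addition of a chiral‑pool β‑zinc ester to a 4‑formylbutenolide; butenolide ⇐ but‑2‑yne‑1,4‑diol, vinyl Grignard and CO2.
5. Ring order: butenolide, γ‑lactone, ring B (six‑membered carbocycle), transient ring A, ten‑membered ring.

Assumption: C1–C15 in the text are the germacrane positions of the target (C1 ketone, C4 carbinol, C5=C6 enol‑lactone alkene, C8 ester carbon, C10 methyl‑bearing carbon, C12 lactone carbonyl, C13 acetoxymethyl carbon); systematic names use their own locants, and bicyclic compounds 15–24 are carried as mixtures at the ring‑fusion carbon C6 (locant 7a), which is planar again in 25.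

## Route

Step 1
Reactants: 1 but-2-yne-1,4-diol; 2 vinylmagnesium bromide; 3 carbon dioxide
Product: 6 4-ethenyl-3-(hydroxymethyl)furan-2(5H)-one, via alkenylmagnesium dialkoxide 4 (not isolated), via dienoic hydroxy acid 5 (not isolated)
Conditions: CH2=CHMgBr (3.5 equiv), CuI (10 mol%), THF, 0 °C to reflux; then CO2, −20 °C to rt; then 2 M HCl
Reagents that add atoms: none
Why: The dialkoxide directs a CuI‑catalysed anti‑carbomagnesiation (vinyl on one alkyne carbon, chelated magnesium trans to it on the other), so carboxylation and acidification give a (Z)‑γ‑hydroxy acid that can only lactonise to the 3‑hydroxymethyl‑4‑vinyl butenolide (alkoxide‑directed carbomagnesiation, carboxylation, lactonisation).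

Step 2
Reactants: 6 4-ethenyl-3-(hydroxymethyl)furan-2(5H)-one
Product: 7 3-{[tert-butyl(dimethyl)silyl]oxymethyl}-4-ethenylfuran-2(5H)-one
Conditions: t‑BuMe2SiCl, imidazole, CH2Cl2, 0 °C to rt
Reagents that add atoms: tert-butyl(chloro)dimethylsilane, CC(C)(C)[Si](C)(C)Cl
Why: Silyl ether formation on the primary allylic alcohol masks the C13 oxygen as a poor leaving group, because an acetate here would be expelled (E1cB) from the furanolate and enolate intermediates of steps 5 and 7 (silyl protection).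

Step 3
Reactants: 7 3-{[tert-butyl(dimethyl)silyl]oxymethyl}-4-ethenylfuran-2(5H)-one
Product: 9 4-{[tert-butyl(dimethyl)silyl]oxymethyl}-5-oxo-2,5-dihydrofuran-3-carbaldehyde, via secondary ozonide 8 (not isolated)
Conditions: O3 (1 equiv, stopped at first blue tinge), CH2Cl2, −78 °C; then Me2S, −78 °C to rt
Reagents that add atoms: ozone, [O-][O+]=O
Why: Ozone cleaves the terminal, more electron‑rich vinyl group in preference to the tetrasubstituted, carbonyl‑deactivated ring alkene, and Me2S reduces the ozonide to the aldehyde (chemoselective ozonolysis).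

Step 4
Reactants: 9 4-{[tert-butyl(dimethyl)silyl]oxymethyl}-5-oxo-2,5-dihydrofuran-3-carbaldehyde; 10 methyl (2R)-3-bromo-2-methylpropanoate
Product: 13 (3S,5R)-5-(4-{[tert-butyl(dimethyl)silyl]oxymethyl}-5-oxo-2,5-dihydrofuran-3-yl)-3-methyloxolan-2-one, via dialkylzinc 11 (not isolated), via hydroxy ester 12 (not isolated)
Conditions: 10 (2.4 equiv), Et2Zn, MnBr2 (5 mol%), CuCl (3 mol%), DMPU, rt, volatiles removed; then 9, Ti(OiPr)4 (2 equiv), (1S,2S)-1,2-bis(trifluoromethanesulfonamido)cyclohexane (8 mol%), toluene, −20 °C; 1 M HCl work‑up; then PPTS (cat.), CH2Cl2, rt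
Reagents that add atoms: none
Why: Bromine–zinc exchange gives the β‑zinc ester without touching the chiral‑pool C10 centre, and the Ti–bis(sulfonamide) catalyst transfers this alkyl group to the Re face of the aldehyde so that C8 is set as R by catalyst control, after which acid closes the trans γ‑lactone (catalytic asymmetric dialkylzinc addition, lactonisation).

Step 5
Reactants: 13 (3S,5R)-5-(4-{[tert-butyl(dimethyl)silyl]oxymethyl}-5-oxo-2,5-dihydrofuran-3-yl)-3-methyloxolan-2-one
Product: 15 (4R,6S)-3-{[tert-butyl(dimethyl)silyl]oxymethyl}-4-hydroxy-6-methyl-4,5,6,7a-tetrahydro-1-benzofuran-2,7-dione, via lithium enolate 14 (not isolated)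
Conditions: LiN(SiMe3)2 (1.1 equiv), THF, −78 to −20 °C; then AcOH, −78 °C
Reagents that add atoms: none
Why: The base removes the butenolide γ‑proton (C6, the most acidic site), the furan‑2‑olate carbon attacks the lactone carbonyl (C1) through a six‑membered transition state, and collapse of the bridged hemiketal frees the C8 alkoxide, which is quenched by the very acidic C6–H of the new β‑keto butenolide, so the equilibrium is driven to enolate 14 and C10 is not epimerised (intramolecular vinylogous Claisen, Dieckmann‑type, forming ring B).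

Step 6
Reactants: 15 (4R,6S)-3-{[tert-butyl(dimethyl)silyl]oxymethyl}-4-hydroxy-6-methyl-4,5,6,7a-tetrahydro-1-benzofuran-2,7-dione; 16 3-methylbut-2-enoyl chloride
Product: 17 (4R,6S)-3-{[tert-butyl(dimethyl)silyl]oxymethyl}-6-methyl-2,7-dioxo-2,4,5,6,7,7a-hexahydro-1-benzofuran-4-yl 3-methylbut-2-enoate
Conditions: 16 (1.05 equiv), pyridine, DMAP (cat.), CH2Cl2, −20 °C
Reagents that add atoms: none
Why: The only free hydroxyl, the secondary C8 alcohol, is esterified by the acid chloride under pyridine/DMAP at low temperature, which avoids deconjugation of the senecioyl group, and this must precede step 7 because a free C8 alkoxide would reopen ring B once C6 is quaternary (acylation).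

Step 7
Reactants: 17 (4R,6S)-3-{[tert-butyl(dimethyl)silyl]oxymethyl}-6-methyl-2,7-dioxo-2,4,5,6,7,7a-hexahydro-1-benzofuran-4-yl 3-methylbut-2-enoate; 18 1-bromopropan-2-one
Product: 19 (4R,6S)-3-{[tert-butyl(dimethyl)silyl]oxymethyl}-6-methyl-2,7-dioxo-7a-(2-oxopropyl)-2,4,5,6,7,7a-hexahydro-1-benzofuran-4-yl 3-methylbut-2-enoate
Conditions: 18, K2CO3 (1.2 equiv), acetone, 0 °C to rt
Reagents that add atoms: none
Why: The C6–H, flanked by the ketone and the butenolide, gives a soft stabilised enolate with carbonate that is C‑alkylated by the α‑bromo ketone to a quaternary centre whose configuration does not matter because C6 becomes sp2 in step 10 (enolate SN2 alkylation).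

Step 8
Reactants: 19 (4R,6S)-3-{[tert-butyl(dimethyl)silyl]oxymethyl}-6-methyl-2,7-dioxo-7a-(2-oxopropyl)-2,4,5,6,7,7a-hexahydro-1-benzofuran-4-yl 3-methylbut-2-enoate; 2 vinylmagnesium bromide
Product: 22 (4R,6S)-3-{[tert-butyl(dimethyl)silyl]oxymethyl}-6-methyl-7a-[(2S)-2-methyl-2-(triethylsilyloxy)but-3-en-1-yl]-2,7-dioxo-2,4,5,6,7,7a-hexahydro-1-benzofuran-4-yl 3-methylbut-2-enoate, via divinylzinc 20 (not isolated), via zinc alkoxide 21 (not isolated)
Conditions: CH2=CHMgBr, ZnCl2, THF, then 1,4‑dioxane and filtration; then 19, Ti(OiPr)4 (1.2 equiv), trans‑cyclohexane‑1,2‑diamine bis(hydroxycamphorsulfonamide) ligand (10 mol%, the enantiomer that delivers to the Re face), toluene, 0 °C; then Et3SiOTf, 2,6‑lutidine, −40 °C; cold dilute HCl quench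
Reagents that add atoms: triethylsilyl trifluoromethanesulfonate, CC[Si](CC)(CC)OS(=O)(=O)C(F)(F)F
Why: The unhindered methyl ketone reacts in preference to the α‑quaternary ring ketone, and the Ti–bis(sulfonamide) diol catalyst delivers vinyl to its Re face (methyl against a neopentyl‑type CH2) to set the C4 carbinol centre by catalyst control, which is silylated at once so that the alkoxide cannot add to the C1 ketone (catalytic asymmetric vinylzinc addition to a ketone, silyl protection).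

Step 9
Reactants: 22 (4R,6S)-3-{[tert-butyl(dimethyl)silyl]oxymethyl}-6-methyl-7a-[(2S)-2-methyl-2-(triethylsilyloxy)but-3-en-1-yl]-2,7-dioxo-2,4,5,6,7,7a-hexahydro-1-benzofuran-4-yl 3-methylbut-2-enoate
Product: 24 (4R,6S)-3-{[tert-butyl(dimethyl)silyl]oxymethyl}-7a-[(2S)-4-iodo-2-methyl-2-(triethylsilyloxy)butyl]-6-methyl-2,7-dioxo-2,4,5,6,7,7a-hexahydro-1-benzofuran-4-yl 3-methylbut-2-enoate, via alkylborane 23 (not isolated)
Conditions: (c‑C6H11)2BH (from BH3·SMe2 and cyclohexene), THF, 0 °C; then NaOAc, ICl, MeOH, 0 °C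
Reagents that add atoms: iodine monochloride, ClI
Why: The bulky dialkylborane adds only to the terminal vinyl group with boron on the terminal carbon (C2), and ICl/NaOAc converts the primary C–B bond into the C–I bond without touching the electron‑poor alkenes or the hindered ketone (anti‑Markovnikov hydroboration–iodination).

Step 10
Reactants: 24 (4R,6S)-3-{[tert-butyl(dimethyl)silyl]oxymethyl}-7a-[(2S)-4-iodo-2-methyl-2-(triethylsilyloxy)butyl]-6-methyl-2,7-dioxo-2,4,5,6,7,7a-hexahydro-1-benzofuran-4-yl 3-methylbut-2-enoate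
Product: 26 (4R,5Z,8R,10S)-4,13-dihydroxy-8-(3-methylbut-2-enoyloxy)-1-oxogermacra-5,7(11)-dien-12,6-olide, via bis-silyl ether 25 (not isolated)
Conditions: Pd(OAc)2 (10 mol%), Xantphos (20 mol%), Cs2CO3 (1.5 equiv), degassed benzene (0.01 M), blue LEDs, rt; then HF·pyridine, pyridine, THF, 0 °C to rt
Reagents that add atoms: none
Why: Proposed new method: photoexcited zerovalent palladium–Xantphos transfers an electron to the primary C–I bond to give a C2 radical and monovalent palladium iodide; the radical adds 6‑exo to the ring‑B ketone carbon C1 (ring A forms), the tertiary alkoxy radical cleaves the C1–C6 bond because this releases a captodative 2‑oxo‑2,5‑dihydrofuran‑5‑yl radical (a four‑atom Dowd–Beckwith‑type 1,5‑acyl shift that builds the C1–C2 bond and the ten‑membered ring), and recombination with palladium followed by β‑hydride loss from C5 gives the (5Z) enol‑lactone alkene (C4 syn to the lactone oxygen avoids allylic strain with C8) while Cs2CO3 returns zerovalent palladium, C4, C8 and C10 being untouched; the closest known reactions are the tin‑hydride Dowd–Beckwith ring expansion of α‑(ω‑haloalkyl) β‑keto esters and visible‑light palladium‑catalysed desaturation of alkyl halides, and fluoride then removes both silyl groups.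

Step 11
Reactants: 26 (4R,5Z,8R,10S)-4,13-dihydroxy-8-(3-methylbut-2-enoyloxy)-1-oxogermacra-5,7(11)-dien-12,6-olide; 27 acetic anhydride
Product: 28 (4R,5Z,8R,10S)-13-acetoxy-4-hydroxy-8-(3-methylbut-2-enoyloxy)-1-oxogermacra-5,7(11)-dien-12,6-olide (CNP0186726.1)
Conditions: 27 (1.2 equiv), pyridine, CH2Cl2, 0 °C
Reagents that add atoms: none
Why: Ac2O/pyridine acetylates only the primary allylic C13 hydroxyl, the tertiary C4 carbinol being inert under these conditions (chemoselective acetylation).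

## Compound list

1 | but-2-yne-1,4-diol | OCC#CCO | starting material
2 | vinylmagnesium bromide | C=C[Mg]Br | starting material
3 | carbon dioxide | O=C=O | starting material
4 | (2Z)-2-(bromomagnesio)-3-ethenylbut-2-ene-1,4-diol bis(bromomagnesium) alkoxide | C=C/C(CO[Mg]Br)=C(\CO[Mg]Br)[Mg]Br | intermediate
5 | (2Z)-2,3-bis(hydroxymethyl)penta-2,4-dienoic acid | C=C/C(CO)=C(\CO)C(=O)O | intermediate
6 | 4-ethenyl-3-(hydroxymethyl)furan-2(5H)-one | OCC1=C(C=C)COC1=O | intermediate
7 | 3-{[tert-butyl(dimethyl)silyl]oxymethyl}-4-ethenylfuran-2(5H)-one | CC(C)(C)[Si](C)(C)OCC1=C(C=C)COC1=O | intermediate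
8 | 3-{[tert-butyl(dimethyl)silyl]oxymethyl}-4-(1,2,4-trioxolan-3-yl)furan-2(5H)-one | CC(C)(C)[Si](C)(C)OCC1=C(C2OCOO2)COC1=O | intermediate
9 | 4-{[tert-butyl(dimethyl)silyl]oxymethyl}-5-oxo-2,5-dihydrofuran-3-carbaldehyde | CC(C)(C)[Si](C)(C)OCC1=C(C=O)COC1=O | intermediate
10 | methyl (2R)-3-bromo-2-methylpropanoate | COC(=O)[C@@H](C)CBr | starting material
11 | bis[(2R)-3-methoxy-2-methyl-3-oxopropyl]zinc | COC(=O)[C@@H](C)C[Zn]C[C@H](C)C(=O)OC | intermediate
12 | methyl (2S,4R)-4-(4-{[tert-butyl(dimethyl)silyl]oxymethyl}-5-oxo-2,5-dihydrofuran-3-yl)-4-hydroxy-2-methylbutanoate | CC(C)(C)[Si](C)(C)OCC1=C(COC1=O)[C@H](O)C[C@H](C)C(=O)OC | intermediate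
13 | (3S,5R)-5-(4-{[tert-butyl(dimethyl)silyl]oxymethyl}-5-oxo-2,5-dihydrofuran-3-yl)-3-methyloxolan-2-one | CC(C)(C)[Si](C)(C)OCC1=C(COC1=O)[C@H]2C[C@H](C)C(=O)O2 | intermediate
14 | lithium (4R,6S)-3-{[tert-butyl(dimethyl)silyl]oxymethyl}-4-hydroxy-6-methyl-2-oxo-2,4,5,6-tetrahydro-1-benzofuran-7-olate | [Li+].CC(C)(C)[Si](C)(C)OCC1=C2[C@H](O)C[C@H](C)C([O-])=C2OC1=O | intermediate
15 | (4R,6S)-3-{[tert-butyl(dimethyl)silyl]oxymethyl}-4-hydroxy-6-methyl-4,5,6,7a-tetrahydro-1-benzofuran-2,7-dione | CC(C)(C)[Si](C)(C)OCC1=C2[C@H](O)C[C@H](C)C(=O)C2OC1=O | intermediate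
16 | 3-methylbut-2-enoyl chloride | CC(C)=CC(Cl)=O | starting material
17 | (4R,6S)-3-{[tert-butyl(dimethyl)silyl]oxymethyl}-6-methyl-2,7-dioxo-2,4,5,6,7,7a-hexahydro-1-benzofuran-4-yl 3-methylbut-2-enoate | CC(C)(C)[Si](C)(C)OCC1=C2[C@H](OC(=O)C=C(C)C)C[C@H](C)C(=O)C2OC1=O | intermediate
18 | 1-bromopropan-2-one | CC(=O)CBr | starting material
19 | (4R,6S)-3-{[tert-butyl(dimethyl)silyl]oxymethyl}-6-methyl-2,7-dioxo-7a-(2-oxopropyl)-2,4,5,6,7,7a-hexahydro-1-benzofuran-4-yl 3-methylbut-2-enoate | CC(C)(C)[Si](C)(C)OCC1=C2[C@H](OC(=O)C=C(C)C)C[C@H](C)C(=O)C2(CC(C)=O)OC1=O | intermediate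
20 | divinylzinc | C=C[Zn]C=C | intermediate
21 | ethenylzinc alkoxide of the (2S)-2-hydroxy-2-methylbut-3-en-1-yl adduct of 19 | CC(C)(C)[Si](C)(C)OCC1=C2[C@H](OC(=O)C=C(C)C)C[C@H](C)C(=O)C2(C[C@](C)(O[Zn]C=C)C=C)OC1=O | intermediate
22 | (4R,6S)-3-{[tert-butyl(dimethyl)silyl]oxymethyl}-6-methyl-7a-[(2S)-2-methyl-2-(triethylsilyloxy)but-3-en-1-yl]-2,7-dioxo-2,4,5,6,7,7a-hexahydro-1-benzofuran-4-yl 3-methylbut-2-enoate | CC(C)(C)[Si](C)(C)OCC1=C2[C@H](OC(=O)C=C(C)C)C[C@H](C)C(=O)C2(C[C@](C)(O[Si](CC)(CC)CC)C=C)OC1=O | intermediate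
23 | (4R,6S)-3-{[tert-butyl(dimethyl)silyl]oxymethyl}-7a-[(2R)-4-(dicyclohexylboranyl)-2-methyl-2-(triethylsilyloxy)butyl]-6-methyl-2,7-dioxo-2,4,5,6,7,7a-hexahydro-1-benzofuran-4-yl 3-methylbut-2-enoate | CC(C)(C)[Si](C)(C)OCC1=C2[C@H](OC(=O)C=C(C)C)C[C@H](C)C(=O)C2(C[C@](C)(O[Si](CC)(CC)CC)CCB(C3CCCCC3)C3CCCCC3)OC1=O | intermediate
24 | (4R,6S)-3-{[tert-butyl(dimethyl)silyl]oxymethyl}-7a-[(2S)-4-iodo-2-methyl-2-(triethylsilyloxy)butyl]-6-methyl-2,7-dioxo-2,4,5,6,7,7a-hexahydro-1-benzofuran-4-yl 3-methylbut-2-enoate | CC(C)(C)[Si](C)(C)OCC1=C2[C@H](OC(=O)C=C(C)C)C[C@H](C)C(=O)C2(C[C@](C)(O[Si](CC)(CC)CC)CCI)OC1=O | intermediate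
25 | (4R,5Z,8R,10S)-13-[tert-butyl(dimethyl)silyloxy]-8-(3-methylbut-2-enoyloxy)-1-oxo-4-(triethylsilyloxy)germacra-5,7(11)-dien-12,6-olide | CC(C)(C)[Si](C)(C)OCC1=C2/C(=C/[C@](C)(O[Si](CC)(CC)CC)CCC(=O)[C@@H](C)C[C@H]2OC(=O)C=C(C)C)OC1=O | intermediate
26 | (4R,5Z,8R,10S)-4,13-dihydroxy-8-(3-methylbut-2-enoyloxy)-1-oxogermacra-5,7(11)-dien-12,6-olide | OCC1=C2/C(=C/[C@](C)(O)CCC(=O)[C@@H](C)C[C@H]2OC(=O)C=C(C)C)OC1=O | intermediate
27 | acetic anhydride | CC(=O)OC(C)=O | starting material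
28 | (4R,5Z,8R,10S)-13-acetoxy-4-hydroxy-8-(3-methylbut-2-enoyloxy)-1-oxogermacra-5,7(11)-dien-12,6-olide | CC(=O)OCC1=C2/C(=C/[C@](C)(O)CCC(=O)[C@@H](C)C[C@H]2OC(=O)C=C(C)C)OC1=O | target

## Step count and risk

Total steps: 11. Longest linear sequence: 11 (steps 1–11; all other inputs are commercial).

Stereochemistry: C10 comes from 10 (chiral pool), C8 is set in step 4, C4 in step 8, and the 5Z alkene in step 10. The C10 centre sits next to the C1 ketone from step 7 on, so only weak, heterogeneous bases are used after that point.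

The three steps most likely to fail:

Step 10 (the new reaction). The primary radical could be lost by simple dehydroiodination or by addition to C7 of the butenolide, 6‑exo attack on a hindered ketone is slow, and the alkene geometry is not enforced by the mechanism. Fallback with known chemistry, setting out from 24 and coming back at 25: Bu3SnH (slow addition) with AIBN in dilute benzene at 80 °C effects the classical reductive Dowd–Beckwith ring expansion to the saturated lactone (4R,8R,10S)-13-[tert-butyl(dimethyl)silyloxy]-8-(3-methylbut-2-enoyloxy)-1-oxo-4-(triethylsilyloxy)germacr-7(11)-en-12,6-olide F1 (both C6 epimers). LiN(SiMe3)2 (1.0 equiv, −78 °C) removes only the butenolide γ‑proton and PhSeBr gives the C6 phenylselanyl derivative F2. H2O2/pyridine at 0 °C gives the selenoxide F3, whose syn‑elimination can only go towards C5 and delivers 25, which is desilylated as in step 10.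

Step 8. Vinyl transfer to a dialkyl ketone next to a second ketone is demanding, and the tertiary metal alkoxide sits 1,4 to the C1 ketone, so it could add to it and expel the furanolate (ring B opening to a nine‑membered lactone). Fallback setting out from 19 and coming back at 24: catalytic asymmetric allylboration of the methyl ketone (allylB(OiPr)2, 3,3'-dibromo-BINOL catalyst, neutral conditions) followed by Et3SiOTf/2,6‑lutidine gives the homoallylic silyl ether (4R,6S)-3-{[tert-butyl(dimethyl)silyl]oxymethyl}-6-methyl-7a-[(2R)-2-methyl-2-(triethylsilyloxy)pent-4-en-1-yl]-2,7-dioxo-2,4,5,6,7,7a-hexahydro-1-benzofuran-4-yl 3-methylbut-2-enoate F4. OsO4 (cat.)/NaIO4/2,6‑lutidine cleaves only the terminal alkene to the aldehyde, the 7a-[(2S)-2-methyl-4-oxo-2-(triethylsilyloxy)butyl] analogue F5. NaBH4 at −78 °C reduces only the aldehyde to the primary alcohol, the 7a-[(2R)-4-hydroxy-2-methyl-2-(triethylsilyloxy)butyl] analogue F6. I2/PPh3/imidazole then gives 24.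

Step 4. The aldehyde is electron‑poor and carries acidic γ‑protons, and the functionalised dialkylzinc is a weak nucleophile, so enolisation or low conversion is possible. Fallback setting out from 9 and coming back at 13: CrCl2‑catalysed asymmetric 2‑(methoxycarbonyl)allylation with methyl 2‑(bromomethyl)acrylate (Mn powder, Cp2ZrCl2, chiral carbazole bis(oxazoline) ligand; non‑basic) gives the hydroxy ester methyl (4R)-4-(4-{[tert-butyl(dimethyl)silyl]oxymethyl}-5-oxo-2,5-dihydrofuran-3-yl)-4-hydroxy-2-methylidenebutanoate F7. PPTS closes it to the α‑methylene lactone (5R)-5-(4-{[tert-butyl(dimethyl)silyl]oxymethyl}-5-oxo-2,5-dihydrofuran-3-yl)-3-methylideneoxolan-2-one F8. Hydrogenation with Ru(OAc)2(BINAP), using the BINAP enantiomer that gives the (3S)‑methyl centre, reduces only the exocyclic alkene and gives 13.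

Further compounds
F1 | step 10 | (4R,8R,10S)-13-[tert-butyl(dimethyl)silyloxy]-8-(3-methylbut-2-enoyloxy)-1-oxo-4-(triethylsilyloxy)germacr-7(11)-en-12,6-olide (C6 epimers) | CC(C)(C)[Si](C)(C)OCC1=C2C(C[C@](C)(O[Si](CC)(CC)CC)CCC(=O)[C@@H](C)C[C@H]2OC(=O)C=C(C)C)OC1=O
F2 | step 10 | 6-(phenylselanyl) derivative of F1 | CC(C)(C)[Si](C)(C)OCC1=C2C([Se]c3ccccc3)(C[C@](C)(O[Si](CC)(CC)CC)CCC(=O)[C@@H](C)C[C@H]2OC(=O)C=C(C)C)OC1=O
F3 | step 10 | 6-(benzeneseleninyl) derivative of F1 (selenoxide) | CC(C)(C)[Si](C)(C)OCC1=C2C([Se](=O)c3ccccc3)(C[C@](C)(O[Si](CC)(CC)CC)CCC(=O)[C@@H](C)C[C@H]2OC(=O)C=C(C)C)OC1=O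
F4 | step 8 | (4R,6S)-3-{[tert-butyl(dimethyl)silyl]oxymethyl}-6-methyl-7a-[(2R)-2-methyl-2-(triethylsilyloxy)pent-4-en-1-yl]-2,7-dioxo-2,4,5,6,7,7a-hexahydro-1-benzofuran-4-yl 3-methylbut-2-enoate | CC(C)(C)[Si](C)(C)OCC1=C2[C@H](OC(=O)C=C(C)C)C[C@H](C)C(=O)C2(C[C@](C)(O[Si](CC)(CC)CC)CC=C)OC1=O
F5 | step 8 | (4R,6S)-3-{[tert-butyl(dimethyl)silyl]oxymethyl}-6-methyl-7a-[(2S)-2-methyl-4-oxo-2-(triethylsilyloxy)butyl]-2,7-dioxo-2,4,5,6,7,7a-hexahydro-1-benzofuran-4-yl 3-methylbut-2-enoate | CC(C)(C)[Si](C)(C)OCC1=C2[C@H](OC(=O)C=C(C)C)C[C@H](C)C(=O)C2(C[C@](C)(O[Si](CC)(CC)CC)CC=O)OC1=O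
F6 | step 8 | (4R,6S)-3-{[tert-butyl(dimethyl)silyl]oxymethyl}-7a-[(2R)-4-hydroxy-2-methyl-2-(triethylsilyloxy)butyl]-6-methyl-2,7-dioxo-2,4,5,6,7,7a-hexahydro-1-benzofuran-4-yl 3-methylbut-2-enoate | CC(C)(C)[Si](C)(C)OCC1=C2[C@H](OC(=O)C=C(C)C)C[C@H](C)C(=O)C2(C[C@](C)(O[Si](CC)(CC)CC)CCO)OC1=O
F7 | step 4 | methyl (4R)-4-(4-{[tert-butyl(dimethyl)silyl]oxymethyl}-5-oxo-2,5-dihydrofuran-3-yl)-4-hydroxy-2-methylidenebutanoate | CC(C)(C)[Si](C)(C)OCC1=C(COC1=O)[C@H](O)CC(=C)C(=O)OC
F8 | step 4 | (5R)-5-(4-{[tert-butyl(dimethyl)silyl]oxymethyl}-5-oxo-2,5-dihydrofuran-3-yl)-3-methylideneoxolan-2-one | CC(C)(C)[Si](C)(C)OCC1=C(COC1=O)[C@H]2CC(=C)C(=O)O2
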